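**Plan**

1. Retrosynthesis: remove the acetyl group, then cut C16–C17 (sp3–sp2) into the ring-bearing redox-active ester 28 (C1–C16, carboxyl on C16) and the (2E,6E)-alkenyl iodide 7 (C17–C23). Ester 28 is cut further at C12–C13 (B-alkyl Suzuki–Miyaura), C11=C12 and C9=C11 (two methylenations), C8–O, C8–CH3 and C4–(CH3)2, back to (S)-Wieland–Miescher ketone 8.
2. Enabling feature: C16 is a primary CH2 whose only nearby unsaturation is the C13=C14 alkene two atoms away, and C17 is the unsubstituted end of the C17=C18 alkene, both remote from rings A and B. A carboxyl on C16 (lost as CO2) and an E-iodide on C17 therefore allow a nickel-mediated radical–alkenyl union that leaves the C3 ketone and the C8 and C23 hydroxyls alone.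
3. Forward: rings A and B come intact from 8. Ring B is elaborated first (C8–CH3, C8–OH, C9 methylene → CH2OH → vinyl) with ring A masked as its dienol ether; ring A is then reduced to the cis fusion and dimethylated at C4. The chain is joined C12–C13 first and C16–C17 last, and acetylation ends the route. Both C5 iodoalkene blocks (5 and 7) come from pent-4-yn-1-ol 1.
4. Stereochemistry: C10 from 8; C8 and C9 by attack anti to the C10 methyl while C5 is still sp2; C5 by β-face conjugate hydride delivery; C13=C14 and C17=C18 from syn carboalumination of 1, kept by retention in both couplings; C21=C22 from a stabilised Wittig reaction.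

Key step: step 20

Assumption: the SMILES is read literally; it places the hydrogen on C5 on the same face as the C10 methyl (rings A and B cis-fused), so the route builds this cis-decalin from 8 and sets C5 by β-face hydride delivery instead of starting from a trans-fused chiral-pool decalin.

Numbering: ring A = C1–C5 and C10 (C3 carbonyl, C4 gem-dimethyl); ring B = C5–C10 (C8 carbinol, C9 bears the chain); chain C11–C22 counted from C9 (methyls on C14, C18, C22); C23 = CH2O. β = face of the C10 methyl, α = opposite face.

**Route**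

Step 1
Reactants: 1 pent-4-yn-1-ol
Product: 3 (E)-5-iodo-4-methylpent-4-en-1-ol, via alkenylalane 2 (not isolated)
Conditions: AlMe3 (3 equiv), Cp2ZrCl2 (0.25 equiv), CH2Cl2, 0 °C → rt; then I2, THF, −30 → 0 °C; aq. K2CO3 work-up
Reagents that add atoms: trimethylaluminium, C[Al](C)C; iodine, II
Why: Zirconium-catalysed Negishi carboalumination adds CH3 and Al syn across the terminal alkyne with Al on the terminal carbon, and iodinolysis with retention should give the E-iodoalkene that later becomes C13=C14 and C17=C18.

Step 2
Reactants: 3 (E)-5-iodo-4-methylpent-4-en-1-ol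
Product: 4 (E)-5-iodo-4-methylpent-4-enal
Conditions: Dess–Martin periodinane, CH2Cl2, 0 °C → rt
Reagents that add atoms: none
Why: Dess–Martin oxidation of a primary alcohol stops at the aldehyde and does not touch the iodoalkene.

Step 3
Reactants: 4 (E)-5-iodo-4-methylpent-4-enal
Product: 5 methyl (E)-5-iodo-4-methylpent-4-enoate
Conditions: I2, KOH, MeOH, 0 °C
Reagents that add atoms: methanol, CO
Why: Oxidative esterification, in which the methyl hemiacetal of the aldehyde is oxidised by hypoiodite to the methyl ester while the electron-poor iodoalkene is left alone.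

Step 4
Reactants: 4 (E)-5-iodo-4-methylpent-4-enal
Product: 6 ethyl (2E,6E)-7-iodo-2,6-dimethylhepta-2,6-dienoate
Conditions: Ph3P=C(CH3)CO2Et, CH2Cl2, rt
Reagents that add atoms: ethyl 2-(triphenylphosphoranylidene)propanoate, CCOC(=O)C(C)=P(c1ccccc1)(c1ccccc1)c1ccccc1
Why: Wittig olefination with a stabilised ylide should give the E-trisubstituted enoate, which becomes the C21=C22 alkene.

Step 5
Reactants: 6 ethyl (2E,6E)-7-iodo-2,6-dimethylhepta-2,6-dienoate
Product: 7 (2E,6E)-7-iodo-2,6-dimethylhepta-2,6-dien-1-ol
Conditions: i-Bu2AlH (2.2 equiv), CH2Cl2, −78 °C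
Reagents that add atoms: none
Why: 1,2-Reduction of the enoate by i-Bu2AlH gives the allylic alcohol without touching either alkene or the C–I bond.

Step 6
Reactants: 8 (S)-Wieland–Miescher ketone
Product: 9 (S)-6-ethoxy-8a-methyl-3,7,8,8a-tetrahydronaphthalen-1(2H)-one (3-ethoxy-3,5-dien-9-one)
Conditions: HC(OEt)3, TsOH·H2O (cat.), EtOH, rt
Reagents that add atoms: triethyl orthoformate, CCOC(OCC)OCC
Why: Dienol ether formation is selective for the conjugated C3 carbonyl over the neopentyl C9 carbonyl (the classical 3-alkoxy-3,5-diene protection of 4-en-3-ones) and keeps C5 sp2, so the C10 methyl stays perpendicular to the ring plane for the face-selective steps that follow.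

Step 7
Reactants: 9 3-ethoxy-3,5-dien-9-one
Product: 11 8-methyl derivative of 9 (both C8 epimers), via lithium enolate 10 (not isolated)
Conditions: LiN(i-Pr)2 (1.1 equiv), THF, −78 °C; then CH3I, −78 → −20 °C
Reagents that add atoms: iodomethane, CI
Why: Kinetic enolate alkylation; only C8 carries acidic hydrogens next to the C9 carbonyl (C10 is quaternary), and the C8 configuration is erased in step 8.

Step 8
Reactants: 11 8-methyl ketone
Product: 13 3-ethoxy-8α-hydroxy-8β-methyl-3,5-dien-9-one, via potassium enolate 12 (not isolated)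
Conditions: KN(SiMe3)2 (1.3 equiv), THF, −78 → −30 °C; then 2-(phenylsulfonyl)-3-phenyloxaziridine, −78 °C; aq. NH4Cl
Reagents that add atoms: 2-(phenylsulfonyl)-3-phenyloxaziridine, O=S(=O)(c1ccccc1)N1OC1c1ccccc1
Why: Davis enolate hydroxylation; the flat C8=C9 enolate should be attacked at C8 anti to the axial C10 methyl, placing OH on the α-face and leaving the C8 methyl β.

Step 9
Reactants: 13 8α-hydroxy ketone
Product: 14 8α-triethylsilyl ether of 13
Conditions: Et3SiOTf (1.5 equiv), 2,6-lutidine (3 equiv), CH2Cl2, −78 → 0 °C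
Reagents that add atoms: triethylsilyl trifluoromethanesulfonate, CC[Si](CC)(CC)OS(=O)(=O)C(F)(F)F
Why: Silylation of the tertiary alcohol with a silyl triflate; the ether blocks α-ketol shift, retro-aldol cleavage and O-methylation in the later basic steps.

Step 10
Reactants: 14 silyloxy ketone
Product: 15 3-ethoxy-9-methylene-8α-(triethylsilyloxy)-8β-methyl-3,5-diene
Conditions: Ph3PCH3Br (4 equiv), KOt-Bu (4 equiv), toluene, 100 °C
Reagents that add atoms: methyltriphenylphosphonium bromide, C[P+](c1ccccc1)(c1ccccc1)c1ccccc1.[Br-]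
Why: Wittig methylenation with excess ylide in hot toluene, the protocol suited to non-enolisable ketones flanked by fully substituted carbons; the ylide can approach C9 along the α-face, which carries no axial substituent.

Step 11
Reactants: 15 9-methylene compound
Product: 17 9β-hydroxymethyl (9α-H) dienol ether, via alkylborane 16 (not isolated)
Conditions: 9-BBN (2.5 equiv), THF, 65 °C; then NaOH (aq), H2O2, 0 °C → rt
Reagents that add atoms: hydrogen peroxide, OO
Why: Hydroboration–oxidation; 9-BBN puts boron on the terminal carbon and should add from the α-face, away from the β-methyls on C8 and C10 that flank C9, so hydrogen enters C9 from the α-face and the CH2OH arm becomes β, while the trisubstituted dienol ether alkenes react far more slowly.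

Step 12
Reactants: 17 primary alcohol
Product: 18 9β-formyl dienol ether (C11 aldehyde)
Conditions: SO3·pyridine, DMSO, i-Pr2NEt, CH2Cl2, 0 °C
Reagents that add atoms: none
Why: Parikh–Doering oxidation gives the aldehyde under mild, non-acidic conditions that should neither epimerise C9 nor harm the dienol ether.

Step 13
Reactants: 18 aldehyde
Product: 19 9β-vinyl dienol ether
Conditions: Ph3PCH3Br, KN(SiMe3)2, THF, −78 → 0 °C
Reagents that add atoms: methyltriphenylphosphonium bromide, C[P+](c1ccccc1)(c1ccccc1)c1ccccc1.[Br-]
Why: Wittig methylenation of the aldehyde at low temperature should be faster than enolisation of the hindered C9–H, so the C9 configuration is kept.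

Step 14
Reactants: 19 9β-vinyl dienol ether
Product: 20 9β-vinyl-8α-(triethylsilyloxy)-8β,10β-dimethyl-4-en-3-one
Conditions: 0.5 M HCl (aq), THF, 0 °C
Reagents that add atoms: water, O
Why: Acid hydrolysis of the dienol ether (protonation at C6, loss of ethanol) regenerates the conjugated enone under conditions too mild to cleave the tertiary silyl ether.

Step 15
Reactants: 20 enone
Product: 21 cis-fused (5β-H) 9β-vinyl-8α-(triethylsilyloxy)-8β,10β-dimethyldecalin-3-one
Conditions: [(Ph3P)CuH]6 (0.35 equiv), H2O (2 equiv), benzene/THF, rt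
Reagents that add atoms: none
Why: Copper hydride conjugate reduction; the bulky reagent should deliver hydride to C5 from the β-face, because the α-trajectory is 1,3-diaxial to the α-hydrogens on C1, C7 and C9 (the bias that gives cis-fused products from 10-methyl-4-en-3-ones), water protonates the copper enolate, and the isolated vinyl group is not reduced.

Step 16
Reactants: 21 cis-fused ketone
Product: 23 4,4-dimethyl ketone (5β-H; 9β-vinyl; 8α-silyloxy), via 4-methyl ketone 22 (not isolated)
Conditions: KOt-Bu (2.3 equiv), CH3I (3 equiv), t-BuOH/THF, 0 °C → rt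
Reagents that add atoms: iodomethane, CI
Why: Thermodynamic enolate alkylation; cis-fused 10-methyl-3-ketones enolise toward C4, and after the first methylation the C4 enolate is also the more substituted one, so both methyl groups should enter at C4.

Step 17
Reactants: 23 4,4-dimethyl vinyl ketone; 5 methyl (E)-5-iodo-4-methylpent-4-enoate
Product: 25 methyl (E)-4-methyl-7-(ring C9)-hept-4-enoate (C9 to C16 chain with CO2CH3 on C16), via alkylborane 24 (not isolated)
Conditions: 9-BBN (1.2 equiv), THF, 0 °C → rt; then 5, PdCl2(dppf) (5 mol %), AsPh3, Cs2CO3, DMF/H2O, rt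
Reagents that add atoms: none
Why: Hydroboration of the monosubstituted alkene with 9-BBN (the C3 carbonyl next to quaternary C4 should react much more slowly) followed by B-alkyl Suzuki–Miyaura coupling, which proceeds with retention and transfers the E geometry of 5 to C13=C14.

Step 18
Reactants: 25 methyl ester
Product: 27 hydroxy acid (free C8–OH; CO2H on C16), via lithium carboxylate 26 (not isolated)
Conditions: LiOH, THF/MeOH/H2O, rt; then 2 M HCl to pH 1, rt
Reagents that add atoms: lithium hydroxide, [Li+].[OH-]
Why: Saponification of the methyl ester followed by acid cleavage of the tertiary silyl ether frees the acid and the C8 hydroxyl in one operation.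

Step 19
Reactants: 27 hydroxy acid
Product: 28 N-acyloxyphthalimide of 27
Conditions: N-hydroxyphthalimide, i-PrN=C=Ni-Pr, DMAP (cat.), CH2Cl2, rt
Reagents that add atoms: N-hydroxyphthalimide, ON1C(=O)c2ccccc2C1=O
Why: Carbodiimide-mediated (Steglich-type) esterification gives the redox-active ester; the hindered tertiary C8–OH should not be acylated.

Step 20
Reactants: 28 N-acyloxyphthalimide; 7 (2E,6E)-7-iodo-2,6-dimethylhepta-2,6-dien-1-ol
Product: 29 C23 alcohol (deacetyl target)
Conditions: 28 (1 equiv), 7 (2 equiv), NiCl2·6H2O (10 mol %), 2,2'-bipyridine (10 mol %), AgNO3 (0.3 equiv), LiCl, DMF, undivided cell, Mg anode, reticulated vitreous carbon cathode, constant current, rt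
Reagents that add atoms: none
Why: Cathodic reduction, relayed by low-valent nickel at the silver-coated cathode, transfers one electron to the N-acyloxyphthalimide, which fragments to phthalimide anion, CO2 and the primary C16 radical, while zerovalent nickel–bipyridine inserts into the C17–I bond of 7 with retention of the E geometry; the alkenylnickel captures the radical and reductive elimination from trivalent nickel forms C16–C17. The closest known reaction type is the nickel-catalysed decarboxylative alkenylation of redox-active esters (electroreductive cross-electrophile form and its alkenylzinc form), which is established for joining 2-methylalk-1-enyl iodides to primary alkyl radicals in polyprenoid chains. No ring is closed and no stereocentre is created, so C5, C8, C9 and C10 are untouched; the only stereochemical demand is retention at C17=C18, secured by the stereospecific oxidative addition. The step needs chemoselectivity over the C3 ketone, the tertiary C8–OH and the free allylic C23–OH, which follows from a radical/nickel manifold that uses no basic or nucleophilic organometallic. The C16 radical is separated from C13=C14 by C15 only, so its sole intramolecular escape is a slow, reversible three-membered ring closure, and capture by nickel should outrun it and keep the C13=C14 geometry.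

Step 21
Reactants: 29 C23 alcohol
Product: 30 target
Conditions: Ac2O (1.5 equiv), pyridine, CH2Cl2, 0 °C → rt
Reagents that add atoms: acetic anhydride, CC(=O)OC(C)=O
Why: Acetylation with acetic anhydride and pyridine is selective for the primary allylic alcohol over the hindered tertiary C8–OH and gives the target.

**Compound list**

1 | pent-4-yn-1-ol | OCCCC#C | starting material
2 | dimethylaluminium (E)-5-(dimethylalumanyl)-4-methylpent-4-en-1-olate | C[Al](C)OCCC/C(C)=C/[Al](C)C | intermediate (not isolated)
3 | (E)-5-iodo-4-methylpent-4-en-1-ol | OCCC/C(C)=C/I | intermediate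
4 | (E)-5-iodo-4-methylpent-4-enal | O=CCC/C(C)=C/I | intermediate
5 | methyl (E)-5-iodo-4-methylpent-4-enoate | COC(=O)CC/C(C)=C/I | intermediate
6 | ethyl (2E,6E)-7-iodo-2,6-dimethylhepta-2,6-dienoate | CCOC(=O)/C(C)=C/CC/C(C)=C/I | intermediate
7 | (2E,6E)-7-iodo-2,6-dimethylhepta-2,6-dien-1-ol | OC/C(C)=C/CC/C(C)=C/I | intermediate
8 | (S)-Wieland–Miescher ketone, (S)-8a-methyl-3,4,8,8a-tetrahydronaphthalene-1,6(2H,7H)-dione | O=C1[C@@]2(C)CCC(=O)C=C2CCC1 | starting material
9 | (S)-6-ethoxy-8a-methyl-3,7,8,8a-tetrahydronaphthalen-1(2H)-one (3-ethoxy-3,5-dien-9-one) | O=C1[C@@]2(C)CCC(OCC)=CC2=CCC1 | intermediate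
10 | lithium C8=C9 enolate of 9 | [Li+].[O-]C=1[C@@]2(C)CCC(OCC)=CC2=CCC=1 | intermediate (not isolated)
11 | 8-methyl derivative of 9, both C8 epimers | O=C1[C@@]2(C)CCC(OCC)=CC2=CCC1C | intermediate
12 | potassium C8=C9 enolate of 11 | [K+].[O-]C=1[C@@]2(C)CCC(OCC)=CC2=CCC=1C | intermediate (not isolated)
13 | 3-ethoxy-8α-hydroxy-8β,10β-dimethyl-3,5-dien-9-one | O=C1[C@@]2(C)CCC(OCC)=CC2=CC[C@@]1(C)O | intermediate
14 | 8α-triethylsilyl ether of 13 | O=C1[C@@]2(C)CCC(OCC)=CC2=CC[C@@]1(C)O[Si](CC)(CC)CC | intermediate
15 | 3-ethoxy-9-methylene-8α-(triethylsilyloxy)-8β,10β-dimethyl-3,5-diene | C=C1[C@@]2(C)CCC(OCC)=CC2=CC[C@@]1(C)O[Si](CC)(CC)CC | intermediate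
16 | C11 B-alkyl-9-borabicyclo[3.3.1]nonane adduct of 15 (9α-H) | C(B1C2CCCC1CCC2)[C@@H]1[C@@]2(C)CCC(OCC)=CC2=CC[C@@]1(C)O[Si](CC)(CC)CC | intermediate (not isolated)
17 | 9β-hydroxymethyl-9α-H dienol ether (C11 alcohol) | OC[C@@H]1[C@@]2(C)CCC(OCC)=CC2=CC[C@@]1(C)O[Si](CC)(CC)CC | intermediate
18 | 9β-formyl dienol ether (C11 aldehyde) | O=C[C@@H]1[C@@]2(C)CCC(OCC)=CC2=CC[C@@]1(C)O[Si](CC)(CC)CC | intermediate
19 | 9β-vinyl dienol ether | C=C[C@@H]1[C@@]2(C)CCC(OCC)=CC2=CC[C@@]1(C)O[Si](CC)(CC)CC | intermediate
20 | 9β-vinyl-8α-(triethylsilyloxy)-8β,10β-dimethyl-4-en-3-one | C=C[C@@H]1[C@@]2(C)CCC(=O)C=C2CC[C@@]1(C)O[Si](CC)(CC)CC | intermediate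
21 | cis-fused (5β-H) 9β-vinyl-8α-(triethylsilyloxy)-8β,10β-dimethyldecalin-3-one | C=C[C@@H]1[C@@]2(C)CCC(=O)C[C@H]2CC[C@@]1(C)O[Si](CC)(CC)CC | intermediate
22 | 4-methyl derivative of 21, both C4 epimers | C=C[C@@H]1[C@@]2(C)CCC(=O)C(C)[C@H]2CC[C@@]1(C)O[Si](CC)(CC)CC | intermediate (not isolated)
23 | 4,4-dimethyl derivative of 21 | C=C[C@@H]1[C@@]2(C)CCC(=O)C(C)(C)[C@H]2CC[C@@]1(C)O[Si](CC)(CC)CC | intermediate
24 | C12 B-alkyl-9-borabicyclo[3.3.1]nonane adduct of 23 | C(C[C@@H]1[C@@]2(C)CCC(=O)C(C)(C)[C@H]2CC[C@@]1(C)O[Si](CC)(CC)CC)B1C2CCCC1CCC2 | intermediate (not isolated)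
25 | methyl (E)-4-methyl-7-(ring C9)-hept-4-enoate, C8 silyl ether | COC(=O)CC/C(C)=C/CC[C@@H]1[C@@]2(C)CCC(=O)C(C)(C)[C@H]2CC[C@@]1(C)O[Si](CC)(CC)CC | intermediate
26 | lithium carboxylate of 25 (silyl ether intact) | [Li+].[O-]C(=O)CC/C(C)=C/CC[C@@H]1[C@@]2(C)CCC(=O)C(C)(C)[C@H]2CC[C@@]1(C)O[Si](CC)(CC)CC | intermediate (not isolated)
27 | (E)-4-methyl-7-(ring C9)-hept-4-enoic acid with free 8α-OH | OC(=O)CC/C(C)=C/CC[C@@H]1[C@@]2(C)CCC(=O)C(C)(C)[C@H]2CC[C@@]1(C)O | intermediate
28 | N-acyloxyphthalimide (redox-active ester) of 27 | O=C(CC/C(C)=C/CC[C@@H]1[C@@]2(C)CCC(=O)C(C)(C)[C@H]2CC[C@@]1(C)O)ON1C(=O)c2ccccc2C1=O | intermediate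
29 | (13E,17E,21E)-C23 alcohol, deacetyl target | OC/C(C)=C/CC/C(C)=C/CC/C(C)=C/CC[C@@H]1[C@@]2(C)CCC(=O)C(C)(C)[C@H]2CC[C@@]1(C)O | intermediate
30 | target | CC(=O)OC/C(C)=C/CC/C(C)=C/CC/C(C)=C/CC[C@@H]1[C@@]2(C)CCC(=O)C(C)(C)[C@H]2CC[C@@]1(C)O | target

**Step count**

Total: 21 steps. Longest linear sequence: 16 steps (8 → 30, steps 6–21). Blocks 5 and 7 take 3 and 4 steps from 1.

**Three steps most likely to fail**

1. Step 16 (gem-dimethylation at C4). What may go wrong: after the first methylation, enolisation toward C2 competes with enolisation toward the now more hindered C4, and the product can be alkylated again, so regioisomeric and over-methylated ketones form. Fallback, from 21 back to 23: limit the alkylation to one equivalent (KOt-Bu 1.05 equiv, CH3I 1.1 equiv) and isolate 22. Convert 22 under equilibrating conditions (Me3SiCl, NaI, Et3N, MeCN) into the tetrasubstituted C3=C4 trimethylsilyl enol ether F1. Cyclopropanate the electron-rich enol ether in preference to the hindered vinyl group (Et2Zn, CH2I2, CH2Cl2, 0 °C; Simmons–Smith reaction) to give the siloxycyclopropane F2. Open F2 with NaOH in MeOH; this breaks the C3–CH2 bond and leaves the former CH2 as the second methyl on C4, giving 23.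

2. Step 10 (methylenation of the C9 ketone). What may go wrong: the ylide may fail to add to a carbonyl flanked by two fully substituted carbons, and prolonged heating with base may cause silyl migration or loss. Fallback, from 13 back to 15: add the small, weakly basic organocerium reagent from Me3SiCH2Li and anhydrous CeCl3 (3 equiv, THF, −78 → 0 °C) to the unprotected ketol 13, where the C8 alkoxide assists addition, to give the β-hydroxysilane diol F3. Peterson elimination with KH in THF gives the tertiary allylic alcohol F4. Silylation (Et3SiOTf, 2,6-lutidine) returns to 15.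

3. Step 15 (conjugate reduction setting C5). What may go wrong: poor facial selectivity of hydride delivery at C5, giving the trans-fused ketone alongside the cis isomer. Fallback, from 17 back to 21: hydrolyse the dienol ether of 17 (0.5 M HCl, THF, 0 °C) to the enone alcohol F5 before the vinyl group exists. Hydrogenate over Pd/C in pyridine (H2, 1 atm), the heterogeneous conditions that classically give cis-fused ketones from 10-methyl-4-en-3-ones, to the cis-fused keto alcohol F6. Oxidise with Dess–Martin periodinane to the keto aldehyde F7. Methylenate the aldehyde in the presence of the C3 ketone with CH2I2, Zn and Ti(Oi-Pr)4 in THF (Takai-type aldehyde-selective methylenation) to reach 21.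

**Further compounds**

F1 | step 16 | C3=C4 trimethylsilyl enol ether of 22 | C=C[C@@H]1[C@@]2(C)CCC(O[Si](C)(C)C)=C(C)[C@H]2CC[C@@]1(C)O[Si](CC)(CC)CC
F2 | step 16 | 3-(trimethylsilyloxy)-4-methyl-3,4-methano derivative (siloxycyclopropane) | C=C[C@@H]1[C@@]2(C)CCC3(O[Si](C)(C)C)CC3(C)[C@H]2CC[C@@]1(C)O[Si](CC)(CC)CC
F3 | step 10 | 9-[(trimethylsilyl)methyl]-8α,9-diol dienol ether | C[Si](C)(C)CC1(O)[C@@]2(C)CCC(OCC)=CC2=CC[C@@]1(C)O
F4 | step 10 | 3-ethoxy-8α-hydroxy-9-methylene-8β,10β-dimethyl-3,5-diene | C=C1[C@@]2(C)CCC(OCC)=CC2=CC[C@@]1(C)O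
F5 | step 15 | 9β-hydroxymethyl-8α-(triethylsilyloxy)-4-en-3-one | OC[C@@H]1[C@@]2(C)CCC(=O)C=C2CC[C@@]1(C)O[Si](CC)(CC)CC
F6 | step 15 | cis-fused (5β-H) 9β-hydroxymethyl-8α-(triethylsilyloxy)decalin-3-one | OC[C@@H]1[C@@]2(C)CCC(=O)C[C@H]2CC[C@@]1(C)O[Si](CC)(CC)CC
F7 | step 15 | cis-fused (5β-H) 9β-formyl-8α-(triethylsilyloxy)decalin-3-one | O=C[C@@H]1[C@@]2(C)CCC(=O)C[C@H]2CC[C@@]1(C)O[Si](CC)(CC)CC
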